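The cyclohexene ring (labdane C12, C13, C14, C15 plus C4' and C5' of the trans-fused nine-membered ring) is read as a Diels–Alder retron whose diene is itself assembled in the same flask. Everything rests on a three-component domino Stille coupling/Diels–Alder reaction of a labdane (E)-alkenyl iodide, tributyl(vinyl)stannane and the strained trans-cyclononene enal made from (−)-β-caryophyllene. Cross-coupling forges C13–C14 and releases the polymerisation-prone diene only beside its dienophile; cycloaddition then forges C15–C5' and C12–C4', makes C13–C14 the ring olefin and sets the quaternary centre C4' together with C5' and C12. A Pinnick oxidation completes the diacid.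

Key step: step 7

Remark: the diterpene half carries labdane numbers (C1 to C20) and the sesquiterpene half primed caryophyllane numbers (C4' = quaternary carbon bearing the carboxyl carbon C12', C5' = adjacent ring-fusion CH). The trans ring olefin of the caryophyllene-derived compounds is 4'Z in CIP terms once C12' carries oxygen. Both terpenes are assumed to be bought as single enantiomers, (−)-β-caryophyllene being 1R,9S.

Step 1
Reactants: 1 trans-communic acid, (12E)-labda-8(17),12,14-trien-19-oic acid
Product: 3 12-oxo-13,14,15,16-tetranorlabd-8(17)-en-19-oic acid, via secondary ozonide 2 (not isolated)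
Conditions: O3 (1.0 equiv, Sudan Red 7B end point), CH2Cl2, −78 °C; then Me2S, −78 °C to rt
Reagents that add atoms: ozone, [O-][O+]=O
Why: Electrophilic ozone should attack the most electron-rich, trisubstituted C12=C13 bond faster than the monosubstituted C14=C15 and the hindered 1,1-disubstituted C8=C17 bonds, so chemoselective ozonolysis with reductive work-up excises C13–C16 as methyl vinyl ketone without touching any stereocentre (any 12Z isomer in the commercial acid converges on the same aldehyde).

Step 2
Reactants: 3 12-oxo-13,14,15,16-tetranorlabd-8(17)-en-19-oic acid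
Product: 4 14,15,16-trinorlabd-8(17)-en-12-yn-19-oic acid
Conditions: dimethyl (1-diazo-2-oxopropyl)phosphonate, K2CO3 (3 equiv), MeOH, 0 °C to rt; then aq. HCl
Reagents that add atoms: dimethyl (1-diazo-2-oxopropyl)phosphonate, CC(=O)C(=[N+]=[N-])P(=O)(OC)OC
Why: Seyferth–Gilbert homologation in its Ohira–Bestmann variant converts the enolisable aldehyde into the terminal alkyne under mild carbonate conditions that leave the carboxylate, the exocyclic olefin and C9 untouched, the diazo carbon becoming C13.

Step 3
Reactants: 4 14,15,16-trinorlabd-8(17)-en-12-yn-19-oic acid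
Product: 6 14,15-dinorlabd-8(17)-en-12-yn-19-oic acid, via dilithio acetylide carboxylate 5 (not isolated)
Conditions: LiN(iPr)2 (2.2 equiv, commercial solution), THF, −78 to 0 °C; MeI (1.2 equiv), −78 °C to rt; then aq. HCl
Reagents that add atoms: iodomethane, CI
Why: Double deprotonation gives a lithium carboxylate/lithium acetylide in which only the acetylide carbon is nucleophilic enough towards iodomethane in THF without a polar cosolvent (acetylide alkylation), which installs C16.

Step 4
Reactants: 6 14,15-dinorlabd-8(17)-en-12-yn-19-oic acid
Product: 8 (12E)-13-iodo-14,15-dinorlabda-8(17),12-dien-19-oic acid (I trans to C11, methyl cis to C11), via bis(zirconocene) intermediate 7 (not isolated)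
Conditions: Cp2Zr(H)Cl (2.4 equiv), THF, rt, 3 h; then I2, THF, 0 °C; then aq. HCl/Na2S2O3
Reagents that add atoms: iodine, II
Why: Syn hydrozirconation (Schwartz reagent) should place zirconium on the less hindered, methyl-bearing C13 once the slight excess of hydride has equilibrated the regioisomers, and iodinolysis with retention then gives the 12E iodide; the first equivalent of reagent is consumed by the acid as a zirconium carboxylate that is released on acidic work-up, and the hindered exocyclic olefin should react far more slowly than the alkyne.

Step 5
Reactants: 9 (−)-β-caryophyllene, (1R,4E,9S)-4,11,11-trimethyl-8-methylidenebicyclo[7.2.0]undec-4-ene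
Product: 12 12'-hydroxy-β-caryophyllene, [(1R,4Z,9S)-11,11-dimethyl-8-methylidenebicyclo[7.2.0]undec-4-en-4-yl]methanol with the trans ring olefin retained, via allylpotassium 10 (not isolated), via potassium allyltrimethoxyborate 11 (not isolated)
Conditions: nBuLi, KOtBu, THF/hexane, −78 to −55 °C; B(OMe)3, −78 °C; then H2O2, aq. NaOH, 0 °C
Reagents that add atoms: hydrogen peroxide, OO
Why: Schlosser superbase metalation should remove a proton from the allylic methyl group (kinetic acidity CH3 > CH2 > CH) to give an allylpotassium whose C4'–C5' torsion is frozen at low temperature and whose endo form is the one that corresponds to the trans ring olefin, so that borylation at the primary terminus and oxidation of the configurationally stable ate complex deliver the primary allylic alcohol with the olefin geometry and C1'/C9' intact.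

Step 6
Reactants: 12 12'-hydroxy-β-caryophyllene
Product: 13 (1R,4Z,9S)-11,11-dimethyl-8-methylidenebicyclo[7.2.0]undec-4-ene-4-carbaldehyde (trans ring olefin, formyl cis to C6')
Conditions: MnO2 (activated, excess), CH2Cl2, rt
Reagents that add atoms: none
Why: Activated MnO2 oxidises only the allylic alcohol, under neutral and non-nucleophilic conditions that give no conjugate-addition pathway by which the strained trans olefin could relax (allylic oxidation).

Step 7
Reactants: 8 (12E)-13-iodo-14,15-dinorlabda-8(17),12-dien-19-oic acid; 13 trans-cyclononene enal (1.5 equiv)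
Product: 14 Diels–Alder adduct, the target skeleton with a formyl group on C4' and the free C19 acid (cyclohexene trans-fused to the nine-membered ring at C4'–C5'; formyl cis to C11 on C12 and cis to C6'), via trans-communic acid 1 (not isolated)
Conditions: tributyl(vinyl)stannane (1.3 equiv), Pd2(dba)3 (5 mol %), AsPh3 (20 mol %), BHT, degassed toluene, 55 °C, 3 h, then 105 °C, 36 h, sealed tube
Reagents that add atoms: tributyl(vinyl)stannane, C=C[Sn](CCCC)(CCCC)CCCC
Why: Zerovalent palladium inserts into the C13–I bond of 8, transmetalation from tin and reductive elimination forge the C13–C14 σ bond with retention of the 12E geometry, and the diene 1 so released is intercepted by enal 13 in a thermal, concerted but asynchronous [4+2] cycloaddition that forges C15–C5' and C12–C4' and turns C13–C14 into the ring olefin; the closest precedent is the domino Stille coupling/Diels–Alder sequence. The six-membered ring C12–C13–C14–C15–C5'–C4' is closed by intermolecular suprafacial [4π+2π] cycloaddition and is the only ring formed. C4' and C5' inherit their trans relationship stereospecifically from the trans ring olefin of 13, and their absolute sense follows from diene approach to the exposed outer face of the dominant cyclononene conformer, the face that peracids also attack in caryophyllene, which is fixed by the trans-fused cyclobutane at C1'/C9'. C12 is set by the endo orientation of the formyl group (secondary orbital overlap) combined with the E diene, which places C11 cis to the formyl group. The step needs ortho regiochemistry, secured by pairing the unsubstituted, most nucleophilic diene terminus C15 with the electrophilic β-carbon C5', and it needs the trans olefin of 13 to survive, which is why a weakly nucleophilic arsine ligand replaces phosphines that could isomerise the enal by reversible conjugate addition. Slow release of 1 beside an excess of 13 should keep diene oligomerisation down.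

Step 8
Reactants: 14 Diels–Alder adduct aldehyde
Product: 15 CNP0330729.1, the C4'/C19 diacid
Conditions: NaClO2, NaH2PO4, 2-methyl-2-butene (excess), tBuOH/THF/H2O, 0 °C to rt
Reagents that add atoms: sodium chlorite, [Na+].[O-]Cl=O
Why: Pinnick (Lindgren–Kraus) oxidation converts the neopentyl aldehyde on the quaternary C4' into the acid with no epimerisable centre nearby, and the excess 2-methyl-2-butene traps hypochlorous acid before it can add to the three olefins.

Compound list
1 | trans-communic acid, (12E)-labda-8(17),12,14-trien-19-oic acid (also re-formed in the flask in step 7) | C=C/C(C)=C/C[C@H]1C(=C)CC[C@@H]2[C@]1(C)CCC[C@]2(C)C(=O)O | starting material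
2 | secondary ozonide (1,2,4-trioxolane spanning C12 and C13, epimer mixture at the two new ring carbons) | C=CC1(C)OOC(C[C@H]2C(=C)CC[C@@H]3[C@]2(C)CCC[C@]3(C)C(=O)O)O1 | intermediate
3 | 12-oxo-13,14,15,16-tetranorlabd-8(17)-en-19-oic acid | O=CC[C@H]1C(=C)CC[C@@H]2[C@]1(C)CCC[C@]2(C)C(=O)O | intermediate
4 | 14,15,16-trinorlabd-8(17)-en-12-yn-19-oic acid | C#CC[C@H]1C(=C)CC[C@@H]2[C@]1(C)CCC[C@]2(C)C(=O)O | intermediate
5 | dilithium salt of 4 (lithium carboxylate, lithium acetylide) | [Li+].[Li+].[C-]#CC[C@H]1C(=C)CC[C@@H]2[C@]1(C)CCC[C@]2(C)C(=O)[O-] | intermediate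
6 | 14,15-dinorlabd-8(17)-en-12-yn-19-oic acid | CC#CC[C@H]1C(=C)CC[C@@H]2[C@]1(C)CCC[C@]2(C)C(=O)O | intermediate
7 | C13 alkenylzirconocene chloride (Zr trans to C11) with the C19 carboxylate bound to a second chlorozirconocene, cyclopentadienyl rings drawn η1 | C/C(=C\C[C@H]1C(=C)CC[C@@H]2[C@]1(C)CCC[C@]2(C)C(=O)O[Zr](Cl)(C3C=CC=C3)C3C=CC=C3)[Zr](Cl)(C3C=CC=C3)C3C=CC=C3 | intermediate
8 | (12E)-13-iodo-14,15-dinorlabda-8(17),12-dien-19-oic acid | C/C(I)=C\C[C@H]1C(=C)CC[C@@H]2[C@]1(C)CCC[C@]2(C)C(=O)O | intermediate
9 | (−)-β-caryophyllene, (1R,4E,9S) | C/C/1=C\CCC(=C)[C@H]2CC([C@@H]2CC1)(C)C | starting material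
10 | allylpotassium from deprotonation of the C12' methyl group (trans ring geometry kept) | [K+].[CH2-]/C/1=C\CCC(=C)[C@H]2CC([C@@H]2CC1)(C)C | intermediate
11 | potassium trimethoxy(β-caryophyllen-12'-yl)borate | [K+].CO[B-](OC)(OC)C/C/1=C\CCC(=C)[C@H]2CC([C@@H]2CC1)(C)C | intermediate
12 | 12'-hydroxy-β-caryophyllene (trans ring olefin, 1R,4Z,9S) | OC/C/1=C\CCC(=C)[C@H]2CC([C@@H]2CC1)(C)C | intermediate
13 | β-caryophyllen-12'-al (trans ring olefin, 1R,4Z,9S) | O=C/C/1=C\CCC(=C)[C@H]2CC([C@@H]2CC1)(C)C | intermediate
14 | Diels–Alder adduct, C4'-carbaldehyde analogue of the target with free C19 acid | C=C1CC[C@H]2CC=C(C)[C@@H](C[C@H]3C(=C)CC[C@@H]4[C@]3(C)CCC[C@]4(C)C(=O)O)[C@]2(C=O)CC[C@@H]2[C@@H]1CC2(C)C | intermediate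
15 | CNP0330729.1 | C=C1CC[C@H]2CC=C(C)[C@@H](C[C@H]3C(=C)CC[C@@H]4[C@]3(C)CCC[C@]4(C)C(=O)O)[C@]2(C(=O)O)CC[C@@H]2[C@@H]1CC2(C)C | target

Total step count: 8. Longest linear sequence: 6 steps (steps 1, 2, 3, 4, 7, 8).

Steps most likely to fail

Step 7. The bimolecular cycloaddition between a trisubstituted enal and a 1,2-disubstituted diene may be too slow at 105 °C, so that the diene oligomerises or the strained enal relaxes to its ring-cis isomer; face and endo selectivity may also be modest. The fallback sets out from 8 and 13 and separates the two events. Stille coupling of 8 alone (Pd2(dba)3, AsPh3, NMP, 25 °C) gives diene 1, which is isolated cold and combined at once with 13 and Me2AlCl (2.2 equiv, the first equivalent being consumed by the acid as its aluminium carboxylate) in CH2Cl2 at −40 °C. Lewis acid activation at low temperature should sharpen ortho and endo selectivity, and the sequence comes back to the route at 14. No compound outside the list is made (none, F0).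

Step 5. Deprotonation may not discriminate between the C12' methyl group and the allylic C7' methylene of the exocyclic olefin, and the allyl anion may relax torsionally to the ring-cis form before it is trapped. The fallback sets out from 9 and accepts loss of geometry, then restores it stereospecifically. Allylic hydroxylation with SeO2 (cat.)/tBuOOH in CH2Cl2 is expected to give mainly the ring-cis alcohol 12'-hydroxyisocaryophyllene F1 (any trans alcohol formed is 12 itself). Silylation (TBSCl, imidazole) gives silyl ether F2. Buffered mCPBA epoxidises the more electron-rich ring olefin to cis-epoxide F3; either face serves. Vedejs olefin inversion (LiPPh2, THF; then MeI) opens the epoxide anti at C5' and eliminates syn, giving the trans silyl ether F4. TBAF then comes back to the route at 12.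

Step 4. Addition of Zr–H across the unsymmetrical alkyne may be incompletely regioselective, and the excess hydride needed for equilibration may also add to the exocyclic C8=C17 olefin. The fallback sets out from 3 and introduces the methyl group last. Ramirez olefination (CBr4, PPh3, Zn, CH2Cl2, 0 °C; aqueous work-up) gives dibromoalkene F5. In place of 8, F5 is heated with tributyl(vinyl)stannane and 13 (Pd2(dba)3, tri(2-furyl)phosphine, toluene): the bromine trans to C11 couples selectively to give the (12Z)-bromodiene F6 in the flask, which cycloadds to 13 to give the vinyl bromide adduct F7. Suzuki–Miyaura methylation of F7 (trimethylboroxine, Pd(dppf)Cl2, K2CO3, dioxane/H2O, 80 °C) installs C16 and comes back to the route at 14.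

Further compounds
F0 | step 7 | none | none
F1 | step 5 | 12'-hydroxyisocaryophyllene, ring-cis olefin (1R,4E,9S) | OC/C/1=C/CCC(=C)[C@H]2CC([C@@H]2CC1)(C)C
F2 | step 5 | tert-butyldimethylsilyl ether of F1 | CC(C)(C)[Si](C)(C)OC/C/1=C/CCC(=C)[C@H]2CC([C@@H]2CC1)(C)C
F3 | step 5 | cis-4',5'-epoxide of F2 (one face isomer drawn, both converge) | CC(C)(C)[Si](C)(C)OC[C@@]12CC[C@@H]3[C@H](CC3(C)C)C(=C)CC[C@@H]1O2
F4 | step 5 | tert-butyldimethylsilyl ether of 12 (trans ring olefin) | CC(C)(C)[Si](C)(C)OC/C/1=C\CCC(=C)[C@H]2CC([C@@H]2CC1)(C)C
F5 | step 4 | 13,13-dibromo-14,15,16-trinorlabda-8(17),12-dien-19-oic acid | BrC(Br)=CC[C@H]1C(=C)CC[C@@H]2[C@]1(C)CCC[C@]2(C)C(=O)O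
F6 | step 4 | (12Z)-13-bromo-16-norlabda-8(17),12,14-trien-19-oic acid (vinyl trans to C11) | C=C/C(Br)=C/C[C@H]1C(=C)CC[C@@H]2[C@]1(C)CCC[C@]2(C)C(=O)O
F7 | step 4 | 13-bromo-16-nor analogue of adduct 14 | C=C1CC[C@H]2CC=C(Br)[C@@H](C[C@H]3C(=C)CC[C@@H]4[C@]3(C)CCC[C@]4(C)C(=O)O)[C@]2(C=O)CC[C@@H]2[C@@H]1CC2(C)C
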